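**Retrosynthetic overview**

1. Target 22 comes from the protected oxepine ester 20 by ester cleavage and desilylation.
2. 20 comes from chromanone 16 by transfer of a hydroxymethyl group from tin to the vinylic carbon (C6–C7), followed by migration of C2 from the phenol oxygen to the new allylic oxygen (O1–C2). The feature that allows this: the ring oxygen O1 sits on C2, which is β to the aryl ketone carbonyl (an oxa-Michael bond), and the ortho-hydroxyl of that ketone can hold the same β-carbon in a temporary chroman-4-one ring.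
3. 16 comes from 1,1-dibromoalkene 11 and the homoallylic zinc reagent from 14 by trans-selective mono-Negishi coupling, which fixes the ring-alkene geometry.
4. 11 comes from chromone ester 5 (conjugate addition of a butenyl group, ozonolysis, dibromoolefination); 5 comes from 2,5-dihydroxyacetophenone and dimethyl oxalate.
5. Ring order: pyranone ring first (step 1, temporary), oxepine ring last (step 9, with opening of the pyranone).

Key step: step 9

Remark: C2 of compounds 7–18 is carried as the racemate on purpose; it becomes planar in 19 and is set in step 9.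
Remark (assumption): the sense of induction of a cinchona squaramide in this seven-membered closure cannot be assigned safely by analogy. The quinidine-derived catalyst is written; its quinine-derived pseudoenantiomer takes its place under the same conditions if that one gives the 2R ether.
Remark: but-3-en-1-ylmagnesium bromide (THF solution) and (tributylstannyl)methanol are taken as purchased.

**Step 1**
Reactants: 1 2,5-dihydroxyacetophenone; 2 dimethyl oxalate
Product: 4 methyl 6-hydroxy-4-oxo-4H-chromene-2-carboxylate, via diketo ester 3 (not isolated)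
Conditions: NaOMe (4 equiv), MeOH, reflux; then conc. HCl, MeOH, reflux
Reagents that add atoms: none
Why: Crossed Claisen condensation of the methyl ketone with the oxalate and acid-promoted cyclodehydration of the 2-hydroxyaryl 1,3-diketone (the classical chromone-2-carboxylate synthesis) build the pyranone ring that later masks the enone.

**Step 2**
Reactants: 4 methyl 6-hydroxy-4-oxo-4H-chromene-2-carboxylate
Product: 5 methyl 4-oxo-6-{[tri(propan-2-yl)silyl]oxy}-4H-chromene-2-carboxylate
Conditions: TIPSCl, imidazole, DMF, rt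
Reagents that add atoms: chlorotri(propan-2-yl)silane, CC(C)[Si](Cl)(C(C)C)C(C)C
Why: Silylation of the only free hydroxyl gives a bulky aryl silyl ether that should survive the organometallic, oxidative and tin hydroxide steps and fall to fluoride at the end.

**Step 3**
Reactants: 5 methyl 4-oxo-6-{[tri(propan-2-yl)silyl]oxy}-4H-chromene-2-carboxylate; 6 but-3-en-1-ylmagnesium bromide (CH2=CHCH2CH2MgBr)
Product: 8 methyl 2-(but-3-en-1-yl)-4-oxo-6-{[tri(propan-2-yl)silyl]oxy}chromane-2-carboxylate (racemic), via silyl enol ether 7 (not isolated)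
Conditions: CuBr·SMe2 (10 mol%), TMSCl (2 equiv), THF, −78 °C; then 1 M aq. HCl, 0 °C
Reagents that add atoms: none
Why: Copper-catalysed, silyl chloride-accelerated conjugate addition of the Grignard reagent to C2 of the chromone (β-carbon of the enone, further activated by the 2-ester) should outrun 1,2-addition at −78 °C, trapping as 7 prevents E1cB opening of the ring, and the quaternary centre C2 forms as the racemate.

**Step 4**
Reactants: 8 methyl 2-(but-3-en-1-yl)-4-oxo-6-{[tri(propan-2-yl)silyl]oxy}chromane-2-carboxylate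
Product: 10 methyl 4-oxo-2-(3-oxopropyl)-6-{[tri(propan-2-yl)silyl]oxy}chromane-2-carboxylate (racemic), via ozonide 9 (not isolated)
Conditions: O3, CH2Cl2, −78 °C, stopped at the first persistent blue colour; then PPh3, −78 °C to rt
Reagents that add atoms: ozone, [O-][O+]=O
Why: Ozonolysis of the monosubstituted alkene, far more reactive than the acylated aryl ring, with reductive work-up gives the aldehyde under neutral conditions that avoid aldol closure onto C3 of the chromanone.

**Step 5**
Reactants: 10 methyl 4-oxo-2-(3-oxopropyl)-6-{[tri(propan-2-yl)silyl]oxy}chromane-2-carboxylate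
Product: 11 methyl 2-(4,4-dibromobut-3-en-1-yl)-4-oxo-6-{[tri(propan-2-yl)silyl]oxy}chromane-2-carboxylate (racemic)
Conditions: CBr4 (2 equiv), PPh3 (2 equiv), Zn dust (2 equiv), CH2Cl2, rt (ylide formation); then 10, 0 °C to rt
Reagents that add atoms: carbon tetrabromide, BrC(Br)(Br)Br
Why: Ramirez dibromoolefination (first stage of the Corey–Fuchs sequence) with zinc-generated Ph3P=CBr2 should convert the aldehyde only, the aryl ketone being inert to this stabilised ylide.

**Step 6**
Reactants: 12 5-bromo-2-methylpent-2-ene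
Product: 13 (2E)-5-bromo-2-methylpent-2-en-1-ol
Conditions: SeO2 (0.3 equiv), t-BuOOH (3 equiv), salicylic acid (0.1 equiv), CH2Cl2, rt
Reagents that add atoms: tert-butyl hydroperoxide, CC(C)(C)OO (oxygen source; SeO2 is the catalytic carrier)
Why: Riley allylic oxidation (ene reaction, then 2,3-sigmatropic shift) of a trisubstituted alkene hydroxylates the methyl group trans to the chain, which sets the E geometry of the terminal allylic alcohol.

**Step 7**
Reactants: 13 (2E)-5-bromo-2-methylpent-2-en-1-ol
Product: 14 {[(2E)-5-bromo-2-methylpent-2-en-1-yl]oxy}(tert-butyl)dimethylsilane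
Conditions: TBSCl, imidazole, CH2Cl2, 0 °C to rt
Reagents that add atoms: tert-butyl(chloro)dimethylsilane, CC(C)(C)[Si](C)(C)Cl
Why: Standard silylation protects the allylic alcohol against the zinc insertion and the coupling steps.

**Step 8**
Reactants: 11 methyl 2-(4,4-dibromobut-3-en-1-yl)-4-oxo-6-{[tri(propan-2-yl)silyl]oxy}chromane-2-carboxylate; 14 {[(2E)-5-bromo-2-methylpent-2-en-1-yl]oxy}(tert-butyl)dimethylsilane
Product: 16 methyl 2-[(3Z,7E)-4-bromo-9-{[tert-butyl(dimethyl)silyl]oxy}-8-methylnona-3,7-dien-1-yl]-4-oxo-6-{[tri(propan-2-yl)silyl]oxy}chromane-2-carboxylate (racemic at C2), via alkylzinc bromide 15 (not isolated)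
Conditions: 14, Zn dust (1.5 equiv), I2 (5 mol%), DMA, 70 °C; solution of 15 decanted from Zn; then 11, PdCl2(DPEphos) (5 mol%), THF/DMA, 0 °C to rt
Reagents that add atoms: none
Why: Direct zinc insertion gives an alkylzinc that tolerates ketone and ester, and the Negishi mono-alkylation of a 1,1-dibromoalkene takes place at the C–Br bond trans to the chain, so the remaining bromine stands cis to C4 (Z), as the ring alkene requires.

**Step 9**
Reactants: 16 methyl 2-[(3Z,7E)-4-bromo-9-{[tert-butyl(dimethyl)silyl]oxy}-8-methylnona-3,7-dien-1-yl]-4-oxo-6-{[tri(propan-2-yl)silyl]oxy}chromane-2-carboxylate; 17 (tributylstannyl)methanol (Bu3SnCH2OH)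
Product: 20 methyl (2R)-6-[(3E)-5-{[tert-butyl(dimethyl)silyl]oxy}-4-methylpent-3-en-1-yl]-2-[2-(2-hydroxy-5-{[tri(propan-2-yl)silyl]oxy}phenyl)-2-oxoethyl]-2,3,4,7-tetrahydrooxepine-2-carboxylate, via allylic alcohol 18 (not isolated), via hydroxyaryl enone 19 (not isolated)
Conditions: Pd(PPh3)4 (5 mol%), 17 (1.5 equiv), toluene, 90 °C; then 0 °C, squaramide from 9-amino-9-deoxy-epi-quinidine and 3,5-bis(trifluoromethyl)aniline (10 mol%), 0 °C to rt, same flask
Reagents that add atoms: none
Why: Proposed new method: a Migita–Kosugi–Stille coupling moves the hydroxymethyl group of 17 onto the vinylic carbon of 16 with retention of the Z geometry (C6–C7 bond, 18), and the amine–squaramide catalyst then opens the chromanone by E1cB retro-oxa-Michael elimination to the 2-hydroxyaryl enone 19 and returns the new allylic hydroxyl to C2 of that enone (O1–C2 bond). The closest known reaction types are the Stille hydroxymethylation of alkenyl halides with Bu3SnCH2OH, the base-catalysed flavanone–chalcone equilibrium, and the asymmetric cycloetherification of hydroxy enones by cinchona amine–thiourea or amine–squaramide catalysts, known for five- and six-membered ethers. The oxepine closes by 7-exo-trig oxa-Michael addition, helped by the cis C5=C6 bond in the tether, and the trade of an aryl ether for an alkyl ether next to a hydrogen-bonded ortho-hydroxyaryl ketone should pull the ring transfer forward. C2 is set by the catalyst, whose squaramide should bind the ketone of 19 while its ammonium-bound alkoxide adds to the Re face of C2 (priorities CO2Me > C3 > CH2), which gives 2R; both enantiomers of 18 converge on achiral 19. The step needs CH2OH and not butyl to leave tin (usual for α-oxygenated stannanes), no Heck-type attack of the vinylpalladium on an enone (the enone stays masked in the chromanone while palladium is active), and one reacting enone geometry, for which fast E/Z exchange of 19 through reclosure to 18 is relied on.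

**Step 10**
Reactants: 20 methyl (2R)-6-[(3E)-5-{[tert-butyl(dimethyl)silyl]oxy}-4-methylpent-3-en-1-yl]-2-[2-(2-hydroxy-5-{[tri(propan-2-yl)silyl]oxy}phenyl)-2-oxoethyl]-2,3,4,7-tetrahydrooxepine-2-carboxylate
Product: 21 (2R)-6-[(3E)-5-{[tert-butyl(dimethyl)silyl]oxy}-4-methylpent-3-en-1-yl]-2-[2-(2-hydroxy-5-{[tri(propan-2-yl)silyl]oxy}phenyl)-2-oxoethyl]-2,3,4,7-tetrahydrooxepine-2-carboxylic acid
Conditions: Me3SnOH (8 equiv), 1,2-dichloroethane, 70 °C, argon; then 5% aq. HCl wash
Reagents that add atoms: trimethyltin hydroxide, C[Sn](C)(C)O (supplies the carboxyl OH oxygen)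
Why: Trimethyltin hydroxide cleaves methyl esters by acyl substitution near neutral pH, which should spare the β-alkoxy ketone from the retro-oxa-Michael opening that hydroxide could cause, so C2 keeps its configuration.

**Step 11**
Reactants: 21 (2R)-6-[(3E)-5-{[tert-butyl(dimethyl)silyl]oxy}-4-methylpent-3-en-1-yl]-2-[2-(2-hydroxy-5-{[tri(propan-2-yl)silyl]oxy}phenyl)-2-oxoethyl]-2,3,4,7-tetrahydrooxepine-2-carboxylic acid
Product: 22 (2R)-2-[2-(2,5-dihydroxyphenyl)-2-oxoethyl]-6-[(3E)-5-hydroxy-4-methylpent-3-en-1-yl]-2,3,4,7-tetrahydrooxepine-2-carboxylic acid (CNP0570804.1)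
Conditions: Bu4NF (3 equiv), AcOH (3 equiv), THF, 0 °C to rt, argon; work-up at pH 3
Reagents that add atoms: none
Why: Acetic acid-buffered fluoride removes the aryl triisopropylsilyl and the primary tert-butyldimethylsilyl ether without basic conditions, leaving the tertiary ether, both alkenes and the C2 stereocentre untouched.

**Compound list**

1 | 2,5-dihydroxyacetophenone | CC(=O)c1cc(O)ccc1O | starting material
2 | dimethyl oxalate | COC(=O)C(=O)OC | starting material
3 | methyl 4-(2,5-dihydroxyphenyl)-2,4-dioxobutanoate | COC(=O)C(=O)CC(=O)c1cc(O)ccc1O | intermediate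
4 | methyl 6-hydroxy-4-oxo-4H-chromene-2-carboxylate | COC(=O)c1cc(=O)c2cc(O)ccc2o1 | intermediate
5 | methyl 4-oxo-6-{[tri(propan-2-yl)silyl]oxy}-4H-chromene-2-carboxylate | COC(=O)c1cc(=O)c2cc(O[Si](C(C)C)(C(C)C)C(C)C)ccc2o1 | intermediate
6 | but-3-en-1-ylmagnesium bromide | C=CCC[Mg]Br | starting material
7 | methyl 2-(but-3-en-1-yl)-6-{[tri(propan-2-yl)silyl]oxy}-4-[(trimethylsilyl)oxy]-2H-chromene-2-carboxylate (racemic) | COC(=O)C1(CCC=C)C=C(O[Si](C)(C)C)c2cc(O[Si](C(C)C)(C(C)C)C(C)C)ccc2O1 | intermediate
8 | methyl 2-(but-3-en-1-yl)-4-oxo-6-{[tri(propan-2-yl)silyl]oxy}chromane-2-carboxylate (racemic) | COC(=O)C1(CCC=C)CC(=O)c2cc(O[Si](C(C)C)(C(C)C)C(C)C)ccc2O1 | intermediate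
9 | methyl 4-oxo-2-[2-(1,2,4-trioxolan-3-yl)ethyl]-6-{[tri(propan-2-yl)silyl]oxy}chromane-2-carboxylate (isomer mixture) | COC(=O)C1(CCC3OCOO3)CC(=O)c2cc(O[Si](C(C)C)(C(C)C)C(C)C)ccc2O1 | intermediate
10 | methyl 4-oxo-2-(3-oxopropyl)-6-{[tri(propan-2-yl)silyl]oxy}chromane-2-carboxylate (racemic) | COC(=O)C1(CCC=O)CC(=O)c2cc(O[Si](C(C)C)(C(C)C)C(C)C)ccc2O1 | intermediate
11 | methyl 2-(4,4-dibromobut-3-en-1-yl)-4-oxo-6-{[tri(propan-2-yl)silyl]oxy}chromane-2-carboxylate (racemic) | COC(=O)C1(CCC=C(Br)Br)CC(=O)c2cc(O[Si](C(C)C)(C(C)C)C(C)C)ccc2O1 | intermediate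
12 | 5-bromo-2-methylpent-2-ene | CC(C)=CCCBr | starting material
13 | (2E)-5-bromo-2-methylpent-2-en-1-ol | C/C(=C\CCBr)CO | intermediate
14 | {[(2E)-5-bromo-2-methylpent-2-en-1-yl]oxy}(tert-butyl)dimethylsilane | C/C(=C\CCBr)CO[Si](C)(C)C(C)(C)C | intermediate
15 | [(3E)-5-{[tert-butyl(dimethyl)silyl]oxy}-4-methylpent-3-en-1-yl]zinc bromide | C/C(=C\CC[Zn]Br)CO[Si](C)(C)C(C)(C)C | intermediate
16 | methyl 2-[(3Z,7E)-4-bromo-9-{[tert-butyl(dimethyl)silyl]oxy}-8-methylnona-3,7-dien-1-yl]-4-oxo-6-{[tri(propan-2-yl)silyl]oxy}chromane-2-carboxylate (racemic at C2) | COC(=O)C1(CC/C=C(\Br)CC/C=C(\C)CO[Si](C)(C)C(C)(C)C)CC(=O)c2cc(O[Si](C(C)C)(C(C)C)C(C)C)ccc2O1 | intermediate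
17 | (tributylstannyl)methanol | CCCC[Sn](CCCC)(CCCC)CO | starting material
18 | methyl 2-[(3Z,7E)-9-{[tert-butyl(dimethyl)silyl]oxy}-4-(hydroxymethyl)-8-methylnona-3,7-dien-1-yl]-4-oxo-6-{[tri(propan-2-yl)silyl]oxy}chromane-2-carboxylate (racemic at C2) | COC(=O)C1(CC/C=C(\CO)CC/C=C(\C)CO[Si](C)(C)C(C)(C)C)CC(=O)c2cc(O[Si](C(C)C)(C(C)C)C(C)C)ccc2O1 | intermediate
19 | methyl 2-[(3Z,7E)-9-{[tert-butyl(dimethyl)silyl]oxy}-4-(hydroxymethyl)-8-methylnona-3,7-dien-1-yl]-4-(2-hydroxy-5-{[tri(propan-2-yl)silyl]oxy}phenyl)-4-oxobut-2-enoate (E/Z mixture at the enone) | COC(=O)C(CC/C=C(\CO)CC/C=C(\C)CO[Si](C)(C)C(C)(C)C)=CC(=O)c1cc(O[Si](C(C)C)(C(C)C)C(C)C)ccc1O | intermediate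
20 | methyl (2R)-6-[(3E)-5-{[tert-butyl(dimethyl)silyl]oxy}-4-methylpent-3-en-1-yl]-2-[2-(2-hydroxy-5-{[tri(propan-2-yl)silyl]oxy}phenyl)-2-oxoethyl]-2,3,4,7-tetrahydrooxepine-2-carboxylate | C/C(=C\CCC1=CCC[C@@](CC(=O)c2cc(O[Si](C(C)C)(C(C)C)C(C)C)ccc2O)(C(=O)OC)OC1)CO[Si](C)(C)C(C)(C)C | intermediate
21 | (2R)-6-[(3E)-5-{[tert-butyl(dimethyl)silyl]oxy}-4-methylpent-3-en-1-yl]-2-[2-(2-hydroxy-5-{[tri(propan-2-yl)silyl]oxy}phenyl)-2-oxoethyl]-2,3,4,7-tetrahydrooxepine-2-carboxylic acid | C/C(=C\CCC1=CCC[C@@](CC(=O)c2cc(O[Si](C(C)C)(C(C)C)C(C)C)ccc2O)(C(=O)O)OC1)CO[Si](C)(C)C(C)(C)C | intermediate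
22 | (2R)-2-[2-(2,5-dihydroxyphenyl)-2-oxoethyl]-6-[(3E)-5-hydroxy-4-methylpent-3-en-1-yl]-2,3,4,7-tetrahydrooxepine-2-carboxylic acid | C/C(=C\CCC1=CCC[C@@](CC(=O)c2cc(O)ccc2O)(C(=O)O)OC1)CO | target

**Step count and risks**

Total step count: 11. Longest linear sequence: 9 steps (steps 1–5 and 8–11 from compound 1); the side-chain branch is steps 6–7.

Steps most likely to fail:

Step 9 (proposed new method). What may go wrong: insufficient face selectivity in the oxa-Michael closure, made worse by partial uncatalysed ring transfer during the hot coupling stage. The fallback sets out from 16 and 17. The Stille coupling alone (Pd(PPh3)4, toluene, 90 °C) is run and allylic alcohol 18 is isolated. DBU (1.1 equiv, toluene, rt, then acidification) then opens the chromanone and closes the oxepine; both are established base-catalysed processes (flavanone–chalcone opening, intramolecular oxa-Michael addition), here driven by the phenoxide and with no demand on face selectivity. This should give the racemic oxepine ester F1. Preparative HPLC on an amylose tris(3,5-dimethylphenylcarbamate) phase separates 20 from its enantiomer, the (2S)-oxepine ester F2. F2 can be returned to F1 with DBU and resolved again. The fallback comes back to the route at 20.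

Step 10. What may go wrong: slow acyl substitution at the hindered ester on the quaternary C2, so that retro-oxa-Michael opening and loss of configuration compete at the temperature needed. The fallback sets out from 20. LiI (10 equiv, EtOAc, reflux) cleaves the ester by SN2 attack of iodide on the methyl carbon, which is indifferent to the hindrance at C2 and non-basic. This should give the lithium carboxylate F5, which 1 M HCl converts into the acid. The fallback comes back to the route at 21.

Step 3. What may go wrong: 1,2-addition of the Grignard reagent to the ester or ketone, or opening of the enolate before it is silylated. The fallback sets out from 2, 6 and 1. Addition of 6 to excess 2 (THF, −78 °C) should give methyl 2-oxohex-5-enoate F3. Kabbe condensation of F3 with 1 (pyrrolidine, MeOH, 60 °C: enamine aldol, dehydration, phenol oxa-Michael closure) should give methyl 2-(but-3-en-1-yl)-6-hydroxy-4-oxochromane-2-carboxylate F4. Silylation (TIPSCl, imidazole, DMF) then gives the butenyl chromanone. The fallback comes back to the route at 8.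

**Further compounds**

F1 | step 9 | methyl 6-[(3E)-5-{[tert-butyl(dimethyl)silyl]oxy}-4-methylpent-3-en-1-yl]-2-[2-(2-hydroxy-5-{[tri(propan-2-yl)silyl]oxy}phenyl)-2-oxoethyl]-2,3,4,7-tetrahydrooxepine-2-carboxylate (racemic) | C/C(=C\CCC1=CCCC(CC(=O)c2cc(O[Si](C(C)C)(C(C)C)C(C)C)ccc2O)(C(=O)OC)OC1)CO[Si](C)(C)C(C)(C)C
F2 | step 9 | methyl (2S)-6-[(3E)-5-{[tert-butyl(dimethyl)silyl]oxy}-4-methylpent-3-en-1-yl]-2-[2-(2-hydroxy-5-{[tri(propan-2-yl)silyl]oxy}phenyl)-2-oxoethyl]-2,3,4,7-tetrahydrooxepine-2-carboxylate | C/C(=C\CCC1=CCC[C@](CC(=O)c2cc(O[Si](C(C)C)(C(C)C)C(C)C)ccc2O)(C(=O)OC)OC1)CO[Si](C)(C)C(C)(C)C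
F5 | step 10 | lithium (2R)-6-[(3E)-5-{[tert-butyl(dimethyl)silyl]oxy}-4-methylpent-3-en-1-yl]-2-[2-(2-hydroxy-5-{[tri(propan-2-yl)silyl]oxy}phenyl)-2-oxoethyl]-2,3,4,7-tetrahydrooxepine-2-carboxylate | [Li+].C/C(=C\CCC1=CCC[C@@](CC(=O)c2cc(O[Si](C(C)C)(C(C)C)C(C)C)ccc2O)(C(=O)[O-])OC1)CO[Si](C)(C)C(C)(C)C
F3 | step 3 | methyl 2-oxohex-5-enoate | COC(=O)C(=O)CCC=C
F4 | step 3 | methyl 2-(but-3-en-1-yl)-6-hydroxy-4-oxochromane-2-carboxylate (racemic) | COC(=O)C1(CCC=C)CC(=O)c2cc(O)ccc2O1
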